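**Retrosynthetic overview**

1. Core numbering used below: ring A = cyclopentane C1(OH)–C2(side chain)–C3–C4–C5(spiro); ring B = cyclohexane C5–C6(hydroxypropyl)–C7(=C(CH3)CHO)–C8–C9–C10(CH3)(OH).
2. Late disconnections: enal ⇐ periodate cleavage of a dioxolane-masked glycol; (2Z,4E)-triene acetate ⇐ butenolide-derived lactol + allylic phosphonate (butenolide ⇐ 3-furyl group on C2); C10 carbinol ⇐ epoxide directed by the C1 hydroxyl; hydroxypropyl chain ⇐ lactone carbonyl + two-carbon Wittig unit.
3. Key disconnection: C7–C8 and C5–C6 by an intramolecular Diels–Alder reaction of allenoate ester 14 of ring-A dienol 8; one operation closes ring B and a temporary γ-lactone and sets the spiro centre C5, C6 and the geometry of the tetrasubstituted C7 alkene.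
4. Enabling feature: the oxygen on C1 (ring A) and C6 (ring B) are 1,3-related across the spiro atom C5 on the same face, and the first carbon of the C6 chain can be carried as a carboxyl, so C1–O–C(=O)–C6 is a three-atom tether from diene terminus C5 to dienophile carbon C6; the C7 alkylidene is the second π bond of an allene whose axis encodes its geometry.
5. Ring order: ring A (step 4; absolute configuration in step 6) → ring B + lactone (step 12) → lactone opened (steps 13–14); a butenolide ring is made and opened late (steps 19–24); acid 13 comes from a Sharpless epoxide by palladium-catalysed carbonylation.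

Key step: step 12

Remark: compounds 1, 3, 9, 25 and 26 are taken as purchasable; in names, "DE" is the C7 substituent (E)-1-[(4R)-2,2-dimethyl-1,3-dioxolan-4-yl]ethylidene (methyl cis to C6) and TBS is tert-butyldimethylsilyl.

**Route**

Step 1
Reactants: 1 pent-3-yn-1-ol
Product: 2 5-iodopent-2-yne
Conditions: I2, PPh3, imidazole, CH2Cl2, 0 °C to rt
Reagents that add atoms: iodine, II
Why: Appel-type iodination (alkoxyphosphonium activation, SN2 by iodide) of a primary alcohol; no stereocentre is involved.

Step 2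
Reactants: 3 methyl 2-(furan-3-yl)acetate; 2 5-iodopent-2-yne
Product: 4 methyl 2-(furan-3-yl)hept-5-ynoate (racemic)
Conditions: LiN(i-Pr)2, THF, −78 °C; then 2, DMPU, −78 to 0 °C
Reagents that add atoms: none
Why: Ester enolate alkylation (SN2) with a primary iodide; the new centre is left racemic on purpose because step 6 equilibrates and sets it.

Step 3
Reactants: 4 methyl 2-(furan-3-yl)hept-5-ynoate
Product: 5 2-(furan-3-yl)hept-5-ynal (racemic)
Conditions: i-Bu2AlH (1.05 equiv), CH2Cl2, −78 °C; aq. potassium sodium tartrate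
Reagents that add atoms: none
Why: Partial reduction of an ester to the aldehyde through the aluminium hemiacetal, which is stable at −78 °C.

Step 4
Reactants: 5 2-(furan-3-yl)hept-5-ynal
Product: 6 (2Z)-2-(but-3-en-2-ylidene)-5-(furan-3-yl)cyclopentan-1-ol (racemic, both C1 epimers)
Conditions: Ni(cod)2 (10 mol %), divinylzinc, THF, 0 °C; aq. NH4Cl
Reagents that add atoms: divinylzinc, C=C[Zn]C=C
Why: Nickel-catalysed alkylative ynal cyclisation: aldehyde and alkyne couple on zerovalent nickel to an oxanickelacyclopentene, vinyl is transferred from zinc and reductive elimination places it cis to the carbinol carbon, so only the Z exocyclic diene should form; this closes ring A, and the carbinol mixture is erased in step 5.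

Step 5
Reactants: 6 (2Z)-2-(but-3-en-2-ylidene)-5-(furan-3-yl)cyclopentan-1-ol
Product: 7 (2Z)-2-(but-3-en-2-ylidene)-5-(furan-3-yl)cyclopentan-1-one (racemic)
Conditions: Dess–Martin periodinane, NaHCO3, CH2Cl2, 0 °C
Reagents that add atoms: none
Why: Dess–Martin oxidation under buffered conditions converges both epimers to one ketone without moving the Z alkene.

Step 6
Reactants: 7 (2Z)-2-(but-3-en-2-ylidene)-5-(furan-3-yl)cyclopentan-1-one
Product: 8 (1R,2Z,5S)-2-(but-3-en-2-ylidene)-5-(furan-3-yl)cyclopentan-1-ol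
Conditions: RuCl2[(S)-xylbinap][(S)-daipen] (cat.), t-BuOK (cat.), H2 (8 atm), i-PrOH, 25 °C
Reagents that add atoms: none
Why: Noyori asymmetric hydrogenation with dynamic kinetic resolution: base racemises the furyl-bearing α-carbon through the enolate, the ruthenium diphosphine/diamine catalyst reduces only C=O and hydride enters anti to the furyl group, so the cis alcohol should result with C1 (R) fixed by the catalyst (antipode chosen accordingly) and C5 (S) by the cis preference.

Step 7
Reactants: 9 (2Z)-3-methylpent-2-en-4-yn-1-ol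
Product: 10 [(2S,3R)-3-ethynyl-3-methyloxiran-2-yl]methanol
Conditions: Ti(OiPr)4 (cat.), L-(+)-diethyl tartrate (cat.), t-BuOOH, 4 Å molecular sieves, CH2Cl2, −20 °C
Reagents that add atoms: tert-butyl hydroperoxide, CC(C)(C)OO
Why: Sharpless asymmetric epoxidation of a trisubstituted allylic alcohol; L-(+)-tartrate directs oxygen to the face that gives the (2S,3R) epoxide, whose quaternary C3 is the centre that matters later.

Step 8
Reactants: 10 [(2S,3R)-3-ethynyl-3-methyloxiran-2-yl]methanol
Product: 11 methyl (aR,5R)-5,6-dihydroxy-4-methylhexa-2,3-dienoate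
Conditions: Pd2(dba)3·CHCl3 (cat.), PPh3, CO (1 atm), MeOH, 25 °C
Reagents that add atoms: carbon monoxide, [C-]#[O+]; methanol, CO
Why: Palladium-catalysed SN2' carbonylation of an alkynyl oxirane: zerovalent palladium attacks the alkyne terminus anti to the breaking propargylic C–O bond, the allenylpalladium inserts CO and methanol releases the ester, so the C3 configuration should be relayed to the (aR) allene axis.

Step 9
Reactants: 11 methyl (aR,5R)-5,6-dihydroxy-4-methylhexa-2,3-dienoate
Product: 12 methyl (aR)-4-[(4R)-2,2-dimethyl-1,3-dioxolan-4-yl]penta-2,3-dienoate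
Conditions: 2,2-dimethoxypropane, PPTS (cat.), CH2Cl2, rt
Reagents that add atoms: 2,2-dimethoxypropane, COC(C)(C)OC
Why: Acetonide formation (transacetalisation) protects the glycol that later becomes the formyl group; no stereocentre is touched.

Step 10
Reactants: 12 methyl (aR)-4-[(4R)-2,2-dimethyl-1,3-dioxolan-4-yl]penta-2,3-dienoate
Product: 13 (aR)-4-[(4R)-2,2-dimethyl-1,3-dioxolan-4-yl]penta-2,3-dienoic acid
Conditions: LiOH, THF/H2O, 0 °C; then 1 M HCl to pH 4, 0 °C
Reagents that add atoms: lithium hydroxide, [Li+].[OH-]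
Why: Saponification at 0 °C, cold enough to avoid base-mediated isomerisation of the allenoate to the alkynoate, which would erase the axis.

Step 11
Reactants: 8 (1R,2Z,5S)-2-(but-3-en-2-ylidene)-5-(furan-3-yl)cyclopentan-1-ol; 13 (aR)-4-[(4R)-2,2-dimethyl-1,3-dioxolan-4-yl]penta-2,3-dienoic acid
Product: 14 (1R,2Z,5S)-2-(but-3-en-2-ylidene)-5-(furan-3-yl)cyclopentyl (aR)-4-[(4R)-2,2-dimethyl-1,3-dioxolan-4-yl]penta-2,3-dienoate
Conditions: N,N'-diisopropylcarbodiimide, DMAP (cat.), CH2Cl2, −20 to 0 °C
Reagents that add atoms: none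
Why: Steglich esterification; acylation occurs at oxygen so C1 keeps its configuration, and low temperature with catalytic DMAP should leave the allene axis intact.

Step 12
Reactants: 14 (1R,2Z,5S)-2-(but-3-en-2-ylidene)-5-(furan-3-yl)cyclopentyl (aR)-4-[(4R)-2,2-dimethyl-1,3-dioxolan-4-yl]penta-2,3-dienoate
Product: 15 (1R,2S,5R,6R)-2-(furan-3-yl)-1-hydroxy-10-methyl-7-DE-spiro[4.5]dec-9-ene-6-carboxylic acid 1,6-lactone (cis-fused γ-lactone)
Conditions: toluene (5 mM), BHT (cat.), 120 °C, sealed tube
Reagents that add atoms: none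
Why: Intramolecular Diels–Alder reaction of an allenoate: the Z-configured diene C5=C10–C9=C8 adds suprafacially and in concert across the ester-conjugated C6=C7 π bond of the allene, the closest known reaction type being the thermal intramolecular Diels–Alder reaction of 2,4-dienyl acrylates and allenecarboxylates to bicyclic γ-lactones. Ring B closes as a cyclohexene in the [4+2] mode, and the γ-lactone closes at the same time as the five-membered ring that contains the tether C1–O–C(=O) (fused mode). C5 is controlled by the C1 stereocentre, because the short tether can bring the dienophile only to the diene face that carries O1, and C6 is controlled by the diene geometry, because a tether on the inner (Z) position of the diene terminus reaches C6 only with the carbonyl exo, which gives the cis-fused lactone (H6 cis to C4). The geometry of the new tetrasubstituted C7 alkene is controlled by the (aR) allene axis: the dioxolanyl group points towards the diene and ends cis to C8, the methyl group ends cis to C6. The step needs periselectivity for the ester-conjugated allene π bond over the distal one and over the furan as a diene, which the three-atom tether (five- against six-membered lactone), the conjugation of that bond with the ester and the poor reach to the furan should secure. High dilution and BHT hold back bimolecular reactions of the allenoate, and the temperature is kept below that at which a 1,5-hydrogen shift of the Z-diene becomes fast.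

Step 13
Reactants: 15 cis-fused γ-lactone
Product: 16 lactol of 15 (C6–CH(OH)–O–C1, both anomers)
Conditions: i-Bu2AlH (1.1 equiv), CH2Cl2, −78 °C; aq. potassium sodium tartrate
Reagents that add atoms: none
Why: Partial reduction of the γ-lactone to the lactol through the aluminium hemiacetal; dioxolane, furan and alkenes are inert.

Step 14
Reactants: 16 lactol of 15
Product: 17 methyl (2E)-3-[(1R,2S,5R,6R)-2-(furan-3-yl)-1-hydroxy-10-methyl-7-DE-spiro[4.5]dec-9-en-6-yl]prop-2-enoate
Conditions: Ph3P=CHCO2Me, toluene, 60 °C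
Reagents that add atoms: methyl (triphenylphosphoranylidene)acetate, COC(=O)C=P(c1ccccc1)(c1ccccc1)c1ccccc1
Why: Wittig olefination of the lactol through its open hydroxy-aldehyde form with a stabilised ylide (E-selective); it adds the two missing chain carbons and frees the C1 hydroxyl, while the closed lactol shields the epimerisable C6.

Step 15
Reactants: 17 methyl (2E)-3-[...spiro[4.5]dec-9-en-6-yl]prop-2-enoate
Product: 18 methyl 3-[(1R,2S,5R,6R)-2-(furan-3-yl)-1-hydroxy-10-methyl-7-DE-spiro[4.5]dec-9-en-6-yl]propanoate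
Conditions: RhCl(PPh3)3 (cat.), H2 (4 atm), toluene, rt
Reagents that add atoms: none
Why: Homogeneous hydrogenation with RhCl(PPh3)3 reduces the unhindered 1,2-disubstituted enoate double bond and should leave the trisubstituted ring alkene, the tetrasubstituted C7 alkene and the furan.

Step 16
Reactants: 18 methyl 3-[...spiro[4.5]dec-9-en-6-yl]propanoate
Product: 19 methyl 3-[(1R,2S,5S,6R,9S,10R)-9,10-epoxy-2-(furan-3-yl)-1-hydroxy-10-methyl-7-DE-spiro[4.5]decan-6-yl]propanoate
Conditions: VO(acac)2 (cat.), t-BuOOH, CH2Cl2, 0 °C to rt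
Reagents that add atoms: tert-butyl hydroperoxide, CC(C)(C)OO
Why: Hydroxyl-directed vanadium-catalysed epoxidation of a homoallylic alcohol: the C1 alkoxide on vanadium delivers oxygen to the C9=C10 face syn to C1, which sets C10; the more remote tetrasubstituted alkene and the furan should react more slowly.

Step 17
Reactants: 19 epoxy ester
Product: 20 (1R,2S,5S,6R,10S)-2-(furan-3-yl)-6-(3-hydroxypropyl)-10-methyl-7-DE-spiro[4.5]decane-1,10-diol
Conditions: LiAlH4, THF, 0 to 40 °C
Reagents that add atoms: none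
Why: Hydride reduction: the ester goes to the primary alcohol and the trisubstituted epoxide is opened by SN2 attack at the less substituted C9, so the C10–O bond and the configuration from step 16 are kept.

Step 18
Reactants: 20 triol
Product: 21 (1R,2S,5S,6R,10S)-6-[3-(TBS-oxy)propyl]-2-(furan-3-yl)-10-methyl-7-DE-spiro[4.5]decane-1,10-diol
Conditions: TBSCl (1.05 equiv), imidazole, CH2Cl2, 0 °C
Reagents that add atoms: tert-butyldimethylsilyl chloride, CC(C)(C)[Si](C)(C)Cl
Why: Silylation, selective for the primary hydroxyl over the hindered secondary and the tertiary one.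

Step 19
Reactants: 21 silyl ether diol
Product: 23 4-[(1R,2S,5S,6R,10S)-6-[3-(TBS-oxy)propyl]-1,10-dihydroxy-10-methyl-7-DE-spiro[4.5]decan-2-yl]furan-2(5H)-one (butenolide), via hydroxybutenolide 22 (not isolated)
Conditions: O2, hν (visible), tetraphenylporphyrin (cat.), i-Pr2NEt, CH2Cl2, −78 °C; then NaBH4, EtOH, 0 °C; then 1 M HCl to pH 4
Reagents that add atoms: oxygen, O=O
Why: Dye-sensitised photooxygenation of the 3-substituted furan ([4+2] addition of singlet oxygen), base-induced opening of the endoperoxide at the less hindered bridgehead C–H, then borohydride reduction of the lactol carbon and lactonisation; the carbonyl ends on the unsubstituted furan α-carbon and the ring fixes the later Z alkene; irradiation is stopped when the furan is consumed because the C7 alkene can react more slowly in an ene fashion.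

Step 20
Reactants: 23 butenolide
Product: 24 4-[(1R,2S,5S,6R,10S)-6-[3-(TBS-oxy)propyl]-1,10-dihydroxy-10-methyl-7-DE-spiro[4.5]decan-2-yl]-2,5-dihydrofuran-2-ol (both anomers)
Conditions: i-Bu2AlH (4 equiv), CH2Cl2, −78 °C; aq. potassium sodium tartrate
Reagents that add atoms: none
Why: Partial reduction of the butenolide to the lactol; the extra hydride covers the two free hydroxyls.

Step 21
Reactants: 25 2-methylprop-2-en-1-ol; 26 1-bromo-3-methylbut-2-ene
Product: 27 6-methyl-2-methylidenehept-5-en-1-ol
Conditions: n-BuLi (2.2 equiv), TMEDA, Et2O, 0 °C to rt; then 26, −78 to 0 °C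
Reagents that add atoms: none
Why: Allylic lithiation of the alkoxide to the dianion and C-alkylation with the allylic bromide.

Step 22
Reactants: 27 6-methyl-2-methylidenehept-5-en-1-ol
Product: 28 2-(bromomethyl)-6-methylhepta-1,5-diene
Conditions: CBr4, PPh3, CH2Cl2, 0 °C
Reagents that add atoms: carbon tetrabromide, BrC(Br)(Br)Br
Why: Appel bromination of a primary allylic alcohol.

Step 23
Reactants: 28 2-(bromomethyl)-6-methylhepta-1,5-diene
Product: 29 diethyl (6-methyl-2-methylidenehept-5-en-1-yl)phosphonate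
Conditions: P(OEt)3, 130 °C
Reagents that add atoms: triethyl phosphite, CCOP(OCC)OCC
Why: Michaelis–Arbuzov reaction of an allylic bromide.

Step 24
Reactants: 24 lactol; 29 diethyl (6-methyl-2-methylidenehept-5-en-1-yl)phosphonate
Product: 30 (2Z,4E)-2-[(1R,2S,5S,6R,10S)-6-[3-(TBS-oxy)propyl]-1,10-dihydroxy-10-methyl-7-DE-spiro[4.5]decan-2-yl]-10-methyl-6-methylideneundeca-2,4,9-trien-1-ol
Conditions: 29 (5 equiv), n-BuLi (5 equiv), THF/DMPU, −78 °C; then 24, −78 to 0 °C
Reagents that add atoms: none
Why: Horner–Wadsworth–Emmons olefination of the lactol (open Z-hydroxy-enal form) with the lithiated allylic phosphonate, E-selective for the new disubstituted alkene; the Z trisubstituted alkene comes unchanged from the ring and excess anion covers the three hydroxyls.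

Step 25
Reactants: 30 trienol
Product: 31 (2Z,4E)-2-[(1R,2S,5S,6R,10S)-6-[3-(TBS-oxy)propyl]-1,10-dihydroxy-10-methyl-7-DE-spiro[4.5]decan-2-yl]-10-methyl-6-methylideneundeca-2,4,9-trien-1-yl acetate
Conditions: AcCl (1.1 equiv), 2,4,6-collidine, CH2Cl2, −78 °C
Reagents that add atoms: acetyl chloride, CC(=O)Cl
Why: Selective acylation of the primary allylic hydroxyl; the hindered secondary and the tertiary hydroxyl should not react under these conditions.

Step 26
Reactants: 31 acetate
Product: 33 target CNP0204268.1, via glycol 32 (not isolated)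
Conditions: AcOH/THF/H2O (3:1:1), 40 °C; then NaHCO3 to pH 7, NaIO4, 0 °C
Reagents that add atoms: none
Why: Acid hydrolysis of the silyl ether and the acetonide, then periodate glycol cleavage (Malaprade reaction) of the only 1,2-diol to the conjugated aldehyde; the alkene geometry from step 12 is kept and the 1,3-diol, acetate and triene are not touched.

**Compound list**

1 | pent-3-yn-1-ol | CC#CCCO | starting material
2 | 5-iodopent-2-yne | CC#CCCI | intermediate
3 | methyl 2-(furan-3-yl)acetate | COC(=O)Cc1ccoc1 | starting material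
4 | methyl 2-(furan-3-yl)hept-5-ynoate (racemic) | COC(=O)C(CCC#CC)c1ccoc1 | intermediate
5 | 2-(furan-3-yl)hept-5-ynal (racemic) | O=CC(CCC#CC)c1ccoc1 | intermediate
6 | (2Z)-2-(but-3-en-2-ylidene)-5-(furan-3-yl)cyclopentan-1-ol (racemic, both C1 epimers) | c3cocc3C1CC/C(=C(\C)C=C)C1O | intermediate
7 | (2Z)-2-(but-3-en-2-ylidene)-5-(furan-3-yl)cyclopentan-1-one (racemic) | c3cocc3C1CC/C(=C(\C)C=C)C1=O | intermediate
8 | (1R,2Z,5S)-2-(but-3-en-2-ylidene)-5-(furan-3-yl)cyclopentan-1-ol | c3cocc3[C@@H]1CC/C(=C(\C)C=C)[C@@H]1O | intermediate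
9 | (2Z)-3-methylpent-2-en-4-yn-1-ol | C#C/C(C)=C\CO | starting material
10 | [(2S,3R)-3-ethynyl-3-methyloxiran-2-yl]methanol | C#C[C@@]1(C)O[C@H]1CO | intermediate
11 | methyl (aR,5R)-5,6-dihydroxy-4-methylhexa-2,3-dienoate | COC(=O)C([H])=[C@]=C(C)[C@@H](O)CO | intermediate
12 | methyl (aR)-4-[(4R)-2,2-dimethyl-1,3-dioxolan-4-yl]penta-2,3-dienoate | COC(=O)C([H])=[C@]=C(C)[C@@H]1COC(C)(C)O1 | intermediate
13 | (aR)-4-[(4R)-2,2-dimethyl-1,3-dioxolan-4-yl]penta-2,3-dienoic acid | OC(=O)C([H])=[C@]=C(C)[C@@H]1COC(C)(C)O1 | intermediate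
14 | (1R,2Z,5S)-2-(but-3-en-2-ylidene)-5-(furan-3-yl)cyclopentyl (aR)-4-[(4R)-2,2-dimethyl-1,3-dioxolan-4-yl]penta-2,3-dienoate | c3cocc3[C@@H]1CC/C(=C(\C)C=C)[C@@H]1OC(=O)C([H])=[C@]=C(C)[C@@H]4COC(C)(C)O4 | intermediate
15 | (1R,2S,5R,6R)-2-(furan-3-yl)-1-hydroxy-10-methyl-7-DE-spiro[4.5]dec-9-ene-6-carboxylic acid 1,6-lactone | c3cocc3[C@@H]1CC[C@]2([C@H](C(=O)O4)/C(=C(\C)[C@@H]5COC(C)(C)O5)CC=C2C)[C@@H]14 | intermediate
16 | lactol of 15 (both anomers) | c3cocc3[C@@H]1CC[C@]2([C@H](C(O)O4)/C(=C(\C)[C@@H]5COC(C)(C)O5)CC=C2C)[C@@H]14 | intermediate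
17 | methyl (2E)-3-[(1R,2S,5R,6R)-2-(furan-3-yl)-1-hydroxy-10-methyl-7-DE-spiro[4.5]dec-9-en-6-yl]prop-2-enoate | c3cocc3[C@@H]1CC[C@]2([C@H](/C=C/C(=O)OC)/C(=C(\C)[C@@H]5COC(C)(C)O5)CC=C2C)[C@@H]1O | intermediate
18 | methyl 3-[(1R,2S,5R,6R)-2-(furan-3-yl)-1-hydroxy-10-methyl-7-DE-spiro[4.5]dec-9-en-6-yl]propanoate | c3cocc3[C@@H]1CC[C@]2([C@H](CCC(=O)OC)/C(=C(\C)[C@@H]5COC(C)(C)O5)CC=C2C)[C@@H]1O | intermediate
19 | methyl 3-[(1R,2S,5S,6R,9S,10R)-9,10-epoxy-2-(furan-3-yl)-1-hydroxy-10-methyl-7-DE-spiro[4.5]decan-6-yl]propanoate | c3cocc3[C@@H]1CC[C@]2([C@H](CCC(=O)OC)/C(=C(\C)[C@@H]5COC(C)(C)O5)C[C@H]6[C@]2(C)O6)[C@@H]1O | intermediate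
20 | (1R,2S,5S,6R,10S)-2-(furan-3-yl)-6-(3-hydroxypropyl)-10-methyl-7-DE-spiro[4.5]decane-1,10-diol | c3cocc3[C@@H]1CC[C@]2([C@H](CCCO)/C(=C(\C)[C@@H]5COC(C)(C)O5)CC[C@]2(C)O)[C@@H]1O | intermediate
21 | (1R,2S,5S,6R,10S)-6-[3-(TBS-oxy)propyl]-2-(furan-3-yl)-10-methyl-7-DE-spiro[4.5]decane-1,10-diol | c3cocc3[C@@H]1CC[C@]2([C@H](CCCO[Si](C)(C)C(C)(C)C)/C(=C(\C)[C@@H]5COC(C)(C)O5)CC[C@]2(C)O)[C@@H]1O | intermediate
22 | 5-hydroxy-4-[core-2-yl]furan-2(5H)-one (core as in 21; hydroxybutenolide) | OC3OC(=O)C=C3[C@@H]1CC[C@]2([C@H](CCCO[Si](C)(C)C(C)(C)C)/C(=C(\C)[C@@H]5COC(C)(C)O5)CC[C@]2(C)O)[C@@H]1O | intermediate (not isolated)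
23 | 4-[core-2-yl]furan-2(5H)-one (butenolide) | O=C3OCC(=C3)[C@@H]1CC[C@]2([C@H](CCCO[Si](C)(C)C(C)(C)C)/C(=C(\C)[C@@H]5COC(C)(C)O5)CC[C@]2(C)O)[C@@H]1O | intermediate
24 | 4-[core-2-yl]-2,5-dihydrofuran-2-ol (both anomers) | OC3OCC(=C3)[C@@H]1CC[C@]2([C@H](CCCO[Si](C)(C)C(C)(C)C)/C(=C(\C)[C@@H]5COC(C)(C)O5)CC[C@]2(C)O)[C@@H]1O | intermediate
25 | 2-methylprop-2-en-1-ol | C=C(C)CO | starting material
26 | 1-bromo-3-methylbut-2-ene | CC(C)=CCBr | starting material
27 | 6-methyl-2-methylidenehept-5-en-1-ol | C=C(CO)CCC=C(C)C | intermediate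
28 | 2-(bromomethyl)-6-methylhepta-1,5-diene | C=C(CBr)CCC=C(C)C | intermediate
29 | diethyl (6-methyl-2-methylidenehept-5-en-1-yl)phosphonate | C=C(CP(=O)(OCC)OCC)CCC=C(C)C | intermediate
30 | (2Z,4E)-2-[core-2-yl]-10-methyl-6-methylideneundeca-2,4,9-trien-1-ol | C=C(/C=C/C=C(\CO)[C@@H]1CC[C@]2([C@H](CCCO[Si](C)(C)C(C)(C)C)/C(=C(\C)[C@@H]5COC(C)(C)O5)CC[C@]2(C)O)[C@@H]1O)CCC=C(C)C | intermediate
31 | acetate of 30 | C=C(/C=C/C=C(\COC(C)=O)[C@@H]1CC[C@]2([C@H](CCCO[Si](C)(C)C(C)(C)C)/C(=C(\C)[C@@H]5COC(C)(C)O5)CC[C@]2(C)O)[C@@H]1O)CCC=C(C)C | intermediate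
32 | (2Z,4E)-2-[(1R,2S,5S,6R,10S)-7-[(2E,3R)-3,4-dihydroxybutan-2-ylidene]-1,10-dihydroxy-6-(3-hydroxypropyl)-10-methylspiro[4.5]decan-2-yl]-10-methyl-6-methylideneundeca-2,4,9-trien-1-yl acetate (glycol) | C=C(/C=C/C=C(\COC(C)=O)[C@@H]1CC[C@]2([C@H](CCCO)/C(=C(\C)[C@@H](O)CO)CC[C@]2(C)O)[C@@H]1O)CCC=C(C)C | intermediate (not isolated)
33 | (2E)-2-[(1R,2S,5S,6R,10S)-2-[(2Z,4E)-1-(acetyloxy)-10-methyl-6-methylideneundeca-2,4,9-trien-2-yl]-1,10-dihydroxy-6-(3-hydroxypropyl)-10-methylspiro[4.5]decan-7-ylidene]propanal (CNP0204268.1) | C=C(/C=C/C=C(\COC(C)=O)[C@@H]1CC[C@]2([C@H](CCCO)/C(=C(\C)C=O)CC[C@]2(C)O)[C@@H]1O)CCC=C(C)C | target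

**Step count and risks**

Total step count: 26. Longest linear sequence: 19 steps (steps 1–6, 11–20, 24–26).

Step 12 (key step). The cycloaddition may be slow, because the ester must reach its less favoured rotamer and the diene terminus is fully substituted. A thermal 1,5-hydrogen shift of the Z-diene or oligomerisation of the allenoate could then overtake it. The fallback replaces the covalent ester tether by a metal template and sets out from 8 and 12. Dienol 8 is converted into its bromomagnesium alkoxide (MeMgBr, 1 equiv, CH2Cl2) and warmed with allenoate 12. Magnesium bridges the alkoxide and the ester carbonyl, a Lewis-acid-templated Diels–Alder reaction known for 2,4-dienols and acrylates, so the dienophile is activated and delivered to the oxygen-bearing diene face. This should give methyl (1R,2S,5R,6R)-2-(furan-3-yl)-1-hydroxy-10-methyl-7-DE-spiro[4.5]dec-9-ene-6-carboxylate F1. Only this cis adduct can lactonise (cat. DBU, toluene), which returns the route to 15.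

Step 19. Ene-type photooxygenation of the electron-rich tetrasubstituted C7 alkene may compete with oxygenation of the furan. The fallback avoids electrophilic oxidants, sets out from 21 and returns at 23. Both free hydroxyls are capped with N-(trimethylsilyl)imidazole to give the 1,10-bis(trimethylsilyl) ether of 21 F2. Lithiation with s-BuLi/TMEDA (THF, −78 °C) should take place at the furan α-position remote from the bulky ring substituent, and B(OMe)3 traps it as the dimethyl furan-2-ylboronate F3. Oxidation with H2O2/NaHCO3 and aqueous citric acid then gives the 2-hydroxyfuran, which tautomerises to the conjugated butenolide with loss of the trimethylsilyl groups, i.e. 23.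

Step 6. Racemisation of the furyl-bearing carbon may not keep pace with hydrogenation, or the base may isomerise the Z-dienone; either would erode enantio- and diastereoselectivity. The fallback sets out from 7 and returns at 8. Luche reduction (NaBH4, CeCl3·7H2O, MeOH, −78 °C) should give the racemic cis alcohol, that is 8 together with its enantiomer (1S,2Z,5R)-2-(but-3-en-2-ylidene)-5-(furan-3-yl)cyclopentan-1-ol F4. Kinetic resolution with Candida antarctica lipase B and vinyl acetate is expected to acylate the (1R) alcohol, giving (1R,2Z,5S)-2-(but-3-en-2-ylidene)-5-(furan-3-yl)cyclopentyl acetate F5, which is separated from F4. Methanolysis (K2CO3, MeOH) returns 8.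

Further compounds
F1 | step 12 | methyl (1R,2S,5R,6R)-2-(furan-3-yl)-1-hydroxy-10-methyl-7-DE-spiro[4.5]dec-9-ene-6-carboxylate | c3cocc3[C@@H]1CC[C@]2([C@H](C(=O)OC)/C(=C(\C)[C@@H]5COC(C)(C)O5)CC=C2C)[C@@H]1O
F2 | step 19 | 1,10-bis(trimethylsilyl) ether of 21 | c3cocc3[C@@H]1CC[C@]2([C@H](CCCO[Si](C)(C)C(C)(C)C)/C(=C(\C)[C@@H]5COC(C)(C)O5)CC[C@]2(C)O[Si](C)(C)C)[C@@H]1O[Si](C)(C)C
F3 | step 19 | dimethyl furan-2-ylboronate of F2 (boron on the furan α-carbon remote from the ring substituent) | COB(OC)c3cc(co3)[C@@H]1CC[C@]2([C@H](CCCO[Si](C)(C)C(C)(C)C)/C(=C(\C)[C@@H]5COC(C)(C)O5)CC[C@]2(C)O[Si](C)(C)C)[C@@H]1O[Si](C)(C)C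
F4 | step 6 | (1S,2Z,5R)-2-(but-3-en-2-ylidene)-5-(furan-3-yl)cyclopentan-1-ol | c3cocc3[C@H]1CC/C(=C(\C)C=C)[C@H]1O
F5 | step 6 | (1R,2Z,5S)-2-(but-3-en-2-ylidene)-5-(furan-3-yl)cyclopentyl acetate | c3cocc3[C@@H]1CC/C(=C(\C)C=C)[C@@H]1OC(C)=O
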